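**Strategy.** Everything rests on disconnecting ring B at C9–C10, the bond between two fully substituted carbons. In one operation, hydrogen-atom transfer from an iron hydride to the C10 exocyclic methylene of 24 creates the C20 methyl and a tertiary C10 radical that adds 6-exo to C9, the oxygen-bearing β-carbon of the C9=C11–C12=O unit of a spiro 3(2H)-furanone; this forms the C9–C10 bond, ring B and both quaternary stereocentres. The precursor is a ring-A 19,6β-lactone bearing the C10 methylene, linked through C6–C7–C8 to the furanone, with C15 masked as a methyl acetal; it comes from three fragments by aldol–lactonisation, acetylide acylation and gold-catalysed ynone cyclisation.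

Key step: step 17

Assumption: labdane numbering is used, and C15 of the spiro ring is carried through the key step as its methyl acetal (both C15 epimers, same ring skeleton) instead of a lactone carbonyl, because a C15 lactone would have to be told apart from the C12 ketone and the 19,6-lactone at the end and is open to β-elimination of O9; C15 becomes sp2 in step 18.

**Route**

Step 1
Reactants: 1 (S)-4-benzyl-3-propanoyl-1,3-oxazolidin-2-one; 2 tert-butyl bromoacetate
Product: 3 tert-butyl (3R)-4-[(4S)-4-benzyl-2-oxo-1,3-oxazolidin-3-yl]-3-methyl-4-oxobutanoate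
Conditions: NaHMDS, THF, −78 °C; then 2, −78 → −40 °C
Reagents that add atoms: none
Why: Evans alkylation, in which the chelated Z-sodium enolate is alkylated on the face away from the benzyl group and so sets C8 (R).

Step 2
Reactants: 3 tert-butyl (3R)-4-[(4S)-4-benzyl-2-oxo-1,3-oxazolidin-3-yl]-3-methyl-4-oxobutanoate
Product: 4 tert-butyl (3R)-4-hydroxy-3-methylbutanoate
Conditions: LiBH4, MeOH (1 equiv), Et2O, 0 °C
Reagents that add atoms: none
Why: Borohydride reductive cleavage of the N-acyloxazolidinone, whose exocyclic carbonyl is far more electrophilic than the hindered tert-butyl ester; the stereocentre is not touched.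

Step 3
Reactants: 4 tert-butyl (3R)-4-hydroxy-3-methylbutanoate
Product: 5 tert-butyl (3R)-3-methyl-4-oxobutanoate
Conditions: Dess–Martin periodinane, CH2Cl2, 0 °C → rt
Reagents that add atoms: none
Why: Dess–Martin oxidation is non-basic, so the α-methyl aldehyde should keep its configuration.

Step 4
Reactants: 5 tert-butyl (3R)-3-methyl-4-oxobutanoate
Product: 6 tert-butyl (3R)-3-methylpent-4-ynoate
Conditions: Ohira–Bestmann reagent, K2CO3, MeOH, 0 °C → rt
Reagents that add atoms: dimethyl (1-diazo-2-oxopropyl)phosphonate, CC(=O)C(=[N+]=[N-])P(=O)(OC)OC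
Why: Seyferth–Gilbert homologation under the mild Ohira–Bestmann conditions turns the aldehyde into the terminal alkyne (C9≡C11) with little risk to the adjacent stereocentre at 0 °C.

Step 5
Reactants: 6 tert-butyl (3R)-3-methylpent-4-ynoate
Product: 7 (3R)-3-methylpent-4-ynal
Conditions: DIBAL-H (1.1 equiv), CH2Cl2, −78 °C; Rochelle salt; used as a solution
Reagents that add atoms: none
Why: Partial DIBAL reduction of the ester stops at the aldehyde because the tetrahedral aluminate is stable at −78 °C.

Step 6
Reactants: 8 methyl 3-oxocyclohex-1-ene-1-carboxylate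
Product: 10 methyl (1S)-1-methyl-3-(trimethylsilyloxy)cyclohex-2-ene-1-carboxylate, via methylzinc enolate 9 (not isolated)
Conditions: Me2Zn, (CuOTf)2·C6H6 (2.5 mol %), chiral sulfonate-NHC–Ag complex (2.5 mol %, enantiomer giving 1S), t-BuOMe, −30 °C; then TMSOTf, −30 → 0 °C
Reagents that add atoms: dimethylzinc, C[Zn]C; trimethylsilyl trifluoromethanesulfonate, C[Si](C)(C)OS(=O)(=O)C(F)(F)F
Why: Cu–NHC-catalysed enantioselective conjugate addition of a dialkylzinc to a β-ester cyclic enone sets the quaternary C4 (methyl C18, ester C19) under ligand control, and O-silylation of the zinc enolate fixes the enolate towards C5.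

Step 7
Reactants: 10 methyl (1S)-1-methyl-3-(trimethylsilyloxy)cyclohex-2-ene-1-carboxylate; 7 (3R)-3-methylpent-4-ynal
Product: 13 (3R,3aR,7aS)-7a-methyl-3-[(2R)-2-methylbut-3-yn-1-yl]hexahydro-2-benzofuran-1,4-dione, via dibutylboron enolate 11 (not isolated), via aldol adduct 12 (not isolated)
Conditions: n-Bu2BOTf, CH2Cl2, −78 → 0 °C (Si→B exchange); 7, −78 °C; pH 7 sodium phosphate buffer–MeOH; then CSA (cat.), toluene, 40 °C
Reagents that add atoms: none
Why: Silicon–boron exchange gives the regiodefined (E)-boron enolate, whose Zimmerman–Traxler aldol should give the 5,6-anti adduct on the enolate face anti to the pseudoaxial C4 methyl (the side of the slimmer, electron-poor ester), and acid-catalysed lactonisation of this cis γ-hydroxy ester, with C5 still epimerisable through the ketone, locks C4–C5–C6 as the cis-fused 19,6-lactone.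

Step 8
Reactants: 13 (3R,3aR,7aS)-7a-methyl-3-[(2R)-2-methylbut-3-yn-1-yl]hexahydro-2-benzofuran-1,4-dione
Product: 14 (3R,3aR,7aS)-7a-methyl-4-methylidene-3-[(2R)-2-methylbut-3-yn-1-yl]hexahydro-2-benzofuran-1(3H)-one
Conditions: Zn, CH2Br2, TiCl4, THF–CH2Cl2, 0 °C → rt
Reagents that add atoms: dibromomethane, BrCBr
Why: Takai–Lombardo methylenation is non-basic, so the β-acyloxy ketone should neither eliminate nor epimerise at C5, and the lactone and terminal alkyne are left alone.

Step 9
Reactants: 15 L-malic acid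
Product: 16 [(2S,4S)-2-tert-butyl-5-oxo-1,3-dioxolan-4-yl]acetic acid
Conditions: t-BuCHO, p-TsOH·H2O (cat.), H2SO4 (cat.), pentane, reflux, Dean–Stark; recrystallisation
Reagents that add atoms: pivalaldehyde, CC(C)(C)C=O
Why: Acid-catalysed acetalisation of the α-hydroxy acid gives the thermodynamically preferred cis-dioxolanone, which stores the malate configuration in the acetal centre.

Step 10
Reactants: 16 [(2S,4S)-2-tert-butyl-5-oxo-1,3-dioxolan-4-yl]acetic acid
Product: 17 [(2S,4R)-4-[(benzyloxy)methyl]-2-tert-butyl-5-oxo-1,3-dioxolan-4-yl]acetic acid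
Conditions: LiHMDS (2.2 equiv), THF, −78 °C; BnOCH2Cl (1.05 equiv), −78 → −30 °C; aq. KHSO4
Reagents that add atoms: benzyl chloromethyl ether, ClCOCc1ccccc1
Why: Self-regeneration of stereocentres: the dioxolanone enolate (as carboxylate dianion) is alkylated trans to the tert-butyl group, so C16 replaces H with retention and sets the quaternary C13.

Step 11
Reactants: 17 [(2S,4R)-4-[(benzyloxy)methyl]-2-tert-butyl-5-oxo-1,3-dioxolan-4-yl]acetic acid
Product: 18 (2S,5R)-5-[(benzyloxy)methyl]-2-tert-butyl-5-(2-hydroxyethyl)-1,3-dioxolan-4-one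
Conditions: BH3·SMe2, THF, 0 °C → rt; MeOH quench
Reagents that add atoms: none
Why: Borane reduces the free carboxylic acid chemoselectively (via the acyloxyborane) and leaves the dioxolanone ester and benzyl ether intact.

Step 12
Reactants: 18 (2S,5R)-5-[(benzyloxy)methyl]-2-tert-butyl-5-(2-hydroxyethyl)-1,3-dioxolan-4-one
Product: 19 [(2S,4R)-4-[(benzyloxy)methyl]-2-tert-butyl-5-oxo-1,3-dioxolan-4-yl]acetaldehyde
Conditions: Dess–Martin periodinane, CH2Cl2, 0 °C → rt; used directly
Reagents that add atoms: none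
Why: Dess–Martin oxidation gives the C15 aldehyde under neutral conditions that should not trigger β-elimination of the dioxolanone oxygen.

Step 13
Reactants: 19 [(2S,4R)-4-[(benzyloxy)methyl]-2-tert-butyl-5-oxo-1,3-dioxolan-4-yl]acetaldehyde
Product: 21 methyl (3R)-3-hydroxy-5-methoxyoxolane-3-carboxylate, via spiro lactol 20 (not isolated)
Conditions: H2 (1 atm), Pd/C, MeOH, rt; filter; then HCl (cat., from AcCl), MeOH, 50 °C
Reagents that add atoms: methanol, CO
Why: Hydrogenolysis frees the C16 hydroxyl, which closes onto the aldehyde as the five-membered lactol, and acidic methanol then gives the methyl acetal (Fischer-type) and methanolyses the dioxolanone to the methyl ester without touching C13.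

Step 14
Reactants: 21 methyl (3R)-3-hydroxy-5-methoxyoxolane-3-carboxylate
Product: 22 (3R)-3-hydroxy-N,5-dimethoxy-N-methyloxolane-3-carboxamide
Conditions: MeNHOMe·HCl, i-PrMgCl, THF, −20 → 0 °C
Reagents that add atoms: N,O-dimethylhydroxylamine hydrochloride, Cl.CNOC
Why: Weinreb amide formation by aminolysis of the ester with the magnesium amide, under basic conditions that the acetal tolerates.

Step 15
Reactants: 14 (3R,3aR,7aS)-7a-methyl-4-methylidene-3-[(2R)-2-methylbut-3-yn-1-yl]hexahydro-2-benzofuran-1(3H)-one; 22 (3R)-3-hydroxy-N,5-dimethoxy-N-methyloxolane-3-carboxamide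
Product: 23 (3R,3aR,7aS)-3-{(2R)-5-[(3R)-3-hydroxy-5-methoxyoxolan-3-yl]-2-methyl-5-oxopent-3-yn-1-yl}-7a-methyl-4-methylidenehexahydro-2-benzofuran-1(3H)-one
Conditions: 14, LDA (1.05 equiv), THF, −78 °C; add 22 pre-treated with LDA (1.0 equiv), −78 → 0 °C; aq. NH4Cl
Reagents that add atoms: none
Why: Weinreb ketone synthesis: the lithium acetylide (C11) adds once to the amide (C12) through a chelated tetrahedral intermediate, while the hindered lactone of 14, which has no α-hydrogen, is not attacked by LDA.

Step 16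
Reactants: 23 (3R,3aR,7aS)-3-{(2R)-5-[(3R)-3-hydroxy-5-methoxyoxolan-3-yl]-2-methyl-5-oxopent-3-yn-1-yl}-7a-methyl-4-methylidenehexahydro-2-benzofuran-1(3H)-one
Product: 24 (3R,3aR,7aS)-3-{(2R)-2-[(5R)-8-methoxy-4-oxo-1,7-dioxaspiro[4.4]non-2-en-2-yl]propyl}-7a-methyl-4-methylidenehexahydro-2-benzofuran-1(3H)-one
Conditions: (Ph3P)AuCl (5 mol %), AgOTf (5 mol %), toluene, rt
Reagents that add atoms: none
Why: Gold(I)-catalysed 5-endo-dig cycloisomerisation of the γ-hydroxy ynone (13-OH onto C9) gives the 3(2H)-furanone under neutral conditions that should not epimerise C8.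

Step 17
Reactants: 24 (3R,3aR,7aS)-3-{(2R)-2-[(5R)-8-methoxy-4-oxo-1,7-dioxaspiro[4.4]non-2-en-2-yl]propyl}-7a-methyl-4-methylidenehexahydro-2-benzofuran-1(3H)-one
Product: 25 (13R)-15-methoxy-12-oxo-9α,13:15,16-diepoxylabdan-19,6β-olide
Conditions: Fe(acac)3 (30 mol %), PhSiH3 (2.5 equiv, slow addition), degassed MeOH–THF, 50 °C
Reagents that add atoms: none
Why: Proposed new method: an iron(III) hydride formed from Fe(acac)3 and PhSiH3 transfers H• to C20 of the 1,1-disubstituted alkene, the nucleophilic tertiary C10 radical adds to C9, the β-carbon of the push–pull 3(2H)-furanone, and the C11 α-keto radical is reduced by Fe(II) and protonated by methanol (chosen so that any acetal exchange is degenerate). The closest known reaction types are MHAT-initiated intramolecular Giese cyclisations that build quaternary ring-fusion carbons and radical additions to the oxygen-bearing carbon of β-alkoxy enoates; joining two fully substituted carbons on a 3(2H)-furanone is not known. Ring B closes 6-exo-trig through a chair in which the C5–C6 bond is equatorial on ring A. C10 is controlled by the rigid cis-fused 19,6-lactone, whose axial C19 carbonyl crowds the β face, so C9 should bond equatorially (trans-decalin) and C20 end axial; C9 is controlled by the same chair, with the C8 methyl and the C11 arm equatorial and the O9–C13 arm axial on the open α face. The step needs trans ring fusion and one C9 face; the lactone and the resident C8 centre favour a single chair, and a wrong C9 epimer could still be equilibrated by base through retro-oxa-Michael and re-addition.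

Step 18
Reactants: 25 (13R)-15-methoxy-12-oxo-9α,13:15,16-diepoxylabdan-19,6β-olide
Product: 26 12-(trimethylsilyloxy)-9α,13:15,16-diepoxylabda-11,14-dien-19,6β-olide
Conditions: TMSOTf (3 equiv), i-Pr2NEt (5 equiv), CH2Cl2, −40 → 0 °C; aq. NaHCO3; used crude
Reagents that add atoms: trimethylsilyl trifluoromethanesulfonate, C[Si](C)(C)OS(=O)(=O)C(F)(F)F
Why: Silyl triflate with a hindered amine converts the ketone into its silyl enol ether (only C11 is enolisable) and, by ionisation of the cyclic methyl acetal to the oxocarbenium ion and loss of H14, eliminates methanol to give the 2,3-dihydrofuran.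

Step 19
Reactants: 26 12-(trimethylsilyloxy)-9α,13:15,16-diepoxylabda-11,14-dien-19,6β-olide
Product: 28 6β,19-dihydroxy-9α,13:15,16-diepoxylabd-14-en-12-one (13R; CNP0176827.1), via silyl enol ether diol 27 (not isolated)
Conditions: LiAlH4, THF, 0 °C → rt; Rochelle-salt work-up; crude 27, K2CO3 (cat.), MeOH, 0 °C
Reagents that add atoms: none
Why: Hydride reduction opens the hindered 19,6-lactone to the 6β,19-diol while C12 is masked as the enol silane (or the enolate derived from it), and mild methanolysis then returns the C12 ketone without changing any stereocentre.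

**Compound list**

1 | (S)-4-benzyl-3-propanoyl-1,3-oxazolidin-2-one | CCC(=O)N1[C@@H](Cc2ccccc2)COC1=O | starting material
2 | tert-butyl bromoacetate | BrCC(=O)OC(C)(C)C | starting material
3 | tert-butyl (3R)-4-[(4S)-4-benzyl-2-oxo-1,3-oxazolidin-3-yl]-3-methyl-4-oxobutanoate | CC(C)(C)OC(=O)C[C@@H](C)C(=O)N1[C@@H](Cc2ccccc2)COC1=O | intermediate
4 | tert-butyl (3R)-4-hydroxy-3-methylbutanoate | CC(C)(C)OC(=O)C[C@@H](C)CO | intermediate
5 | tert-butyl (3R)-3-methyl-4-oxobutanoate | CC(C)(C)OC(=O)C[C@@H](C)C=O | intermediate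
6 | tert-butyl (3R)-3-methylpent-4-ynoate | CC(C)(C)OC(=O)C[C@@H](C)C#C | intermediate
7 | (3R)-3-methylpent-4-ynal | O=CC[C@@H](C)C#C | intermediate
8 | methyl 3-oxocyclohex-1-ene-1-carboxylate | COC(=O)C1=CC(=O)CCC1 | starting material
9 | methylzinc enolate of methyl (1S)-1-methyl-3-oxocyclohexane-1-carboxylate | COC(=O)[C@]1(C)C=C(O[Zn]C)CCC1 | intermediate (not isolated)
10 | methyl (1S)-1-methyl-3-(trimethylsilyloxy)cyclohex-2-ene-1-carboxylate | COC(=O)[C@]1(C)C=C(O[Si](C)(C)C)CCC1 | intermediate
11 | dibutylboron enolate corresponding to 10 | COC(=O)[C@]1(C)C=C(OB(CCCC)CCCC)CCC1 | intermediate (not isolated)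
12 | methyl (1S,2R)-2-[(1R,3R)-1-hydroxy-3-methylpent-4-yn-1-yl]-1-methyl-3-oxocyclohexane-1-carboxylate (aldol adduct) | COC(=O)[C@@]1(C)CCCC(=O)[C@H]1[C@H](O)C[C@@H](C)C#C | intermediate (not isolated)
13 | (3R,3aR,7aS)-7a-methyl-3-[(2R)-2-methylbut-3-yn-1-yl]hexahydro-2-benzofuran-1,4-dione (keto 19,6-lactone) | O=C1CCC[C@]2(C)C(=O)O[C@H](C[C@@H](C)C#C)[C@H]12 | intermediate
14 | (3R,3aR,7aS)-7a-methyl-4-methylidene-3-[(2R)-2-methylbut-3-yn-1-yl]hexahydro-2-benzofuran-1(3H)-one | C=C1CCC[C@]2(C)C(=O)O[C@H](C[C@@H](C)C#C)[C@H]12 | intermediate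
15 | L-malic acid | O[C@@H](CC(=O)O)C(=O)O | starting material
16 | [(2S,4S)-2-tert-butyl-5-oxo-1,3-dioxolan-4-yl]acetic acid | CC(C)(C)[C@H]1O[C@@H](CC(=O)O)C(=O)O1 | intermediate
17 | [(2S,4R)-4-[(benzyloxy)methyl]-2-tert-butyl-5-oxo-1,3-dioxolan-4-yl]acetic acid | CC(C)(C)[C@H]1O[C@](CC(=O)O)(COCc2ccccc2)C(=O)O1 | intermediate
18 | (2S,5R)-5-[(benzyloxy)methyl]-2-tert-butyl-5-(2-hydroxyethyl)-1,3-dioxolan-4-one | CC(C)(C)[C@H]1O[C@](CCO)(COCc2ccccc2)C(=O)O1 | intermediate
19 | [(2S,4R)-4-[(benzyloxy)methyl]-2-tert-butyl-5-oxo-1,3-dioxolan-4-yl]acetaldehyde | CC(C)(C)[C@H]1O[C@](CC=O)(COCc2ccccc2)C(=O)O1 | intermediate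
20 | (2S,5R)-2-tert-butyl-8-hydroxy-1,3,7-trioxaspiro[4.4]nonan-4-one (spiro lactol, C8 epimers) | CC(C)(C)[C@H]1O[C@@]2(CC(O)OC2)C(=O)O1 | intermediate (not isolated)
21 | methyl (3R)-3-hydroxy-5-methoxyoxolane-3-carboxylate (C5 epimers) | COC(=O)[C@@]1(O)CC(OC)OC1 | intermediate
22 | (3R)-3-hydroxy-N,5-dimethoxy-N-methyloxolane-3-carboxamide (C5 epimers) | CON(C)C(=O)[C@@]1(O)CC(OC)OC1 | intermediate
23 | (3R,3aR,7aS)-3-{(2R)-5-[(3R)-3-hydroxy-5-methoxyoxolan-3-yl]-2-methyl-5-oxopent-3-yn-1-yl}-7a-methyl-4-methylidenehexahydro-2-benzofuran-1(3H)-one (hydroxy ynone) | C=C1CCC[C@]2(C)C(=O)O[C@H](C[C@@H](C)C#CC(=O)[C@@]3(O)CC(OC)OC3)[C@H]12 | intermediate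
24 | (3R,3aR,7aS)-3-{(2R)-2-[(5R)-8-methoxy-4-oxo-1,7-dioxaspiro[4.4]non-2-en-2-yl]propyl}-7a-methyl-4-methylidenehexahydro-2-benzofuran-1(3H)-one (key-step precursor, C15 epimers) | C=C1CCC[C@]2(C)C(=O)O[C@H](C[C@@H](C)C3=CC(=O)[C@]4(CC(OC)OC4)O3)[C@H]12 | intermediate
25 | (13R)-15-methoxy-12-oxo-9α,13:15,16-diepoxylabdan-19,6β-olide (key-step product, C15 epimers) | C[C@@H]1C[C@@H](O3)[C@H]2[C@@](C)(C3=O)CCC[C@]2(C)[C@@]12CC(=O)[C@]1(CC(OC)OC1)O2 | intermediate
26 | 12-(trimethylsilyloxy)-9α,13:15,16-diepoxylabda-11,14-dien-19,6β-olide | C[C@@H]1C[C@@H](O3)[C@H]2[C@@](C)(C3=O)CCC[C@]2(C)[C@@]12C=C(O[Si](C)(C)C)[C@]1(C=COC1)O2 | intermediate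
27 | 12-(trimethylsilyloxy)-9α,13:15,16-diepoxylabda-11,14-diene-6β,19-diol | C[C@@H]1C[C@@H](O)[C@H]2[C@@](C)(CO)CCC[C@]2(C)[C@@]12C=C(O[Si](C)(C)C)[C@]1(C=COC1)O2 | intermediate (not isolated)
28 | 6β,19-dihydroxy-9α,13:15,16-diepoxylabd-14-en-12-one (13R; CNP0176827.1) | C[C@@H]1C[C@@H](O)[C@H]2[C@@](C)(CO)CCC[C@]2(C)[C@@]12CC(=O)[C@]1(C=COC1)O2 | target

**Step count.** Total: 19 steps. Longest linear sequence: 12 steps (1–5, 7, 8, 15–19).

**Steps most likely to fail**

1. Step 17 (proposed new method). The 6-exo addition to the hindered, weakly electrophilic C9 may be too slow, so that the C10 radical is quenched by the hydride source (net hydrogenation of the alkene) or the alkene isomerises; addition through the axial trajectory would give the cis-fused isomer. Fallback, by known reactions: generate the same C10 radical without any hydrogen donor. Starting from 24, Mukaiyama hydration (Mn(dpm)3, PhSiH3, O2, i-PrOH) gives the tertiary alcohol F1. Acylation with methyl chlorooxoacetate (Et3N, DMAP) gives the tert-alkyl methyl oxalate F2, and half-hydrolysis with CsOH gives the caesium oxalate F3. Visible-light photoredox decarboxylation (Ir[dF(CF3)ppy]2(dtbbpy)PF6, DME–DMF, water, blue light) then releases the tertiary radical for the Giese cyclisation, a known way to make quaternary carbons from tertiary alcohols. The fallback comes back to the route at 25.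

2. Step 7. The aldol may show poor facial selectivity at C5 or poor simple (anti/syn) selectivity, so that after lactonisation the C6-epimeric cis-lactone predominates. Fallback: replace kinetic control by stereochemical correction through invertive lactonisation. Starting from 10 and 7, the aldol mixture is lactonised under equilibrating conditions (CSA, 60 °C, C5 epimerising through the ketone), which turns the unwanted adducts into the 6-epi keto lactone F4. Takai–Lombardo methylenation gives the 6-epi methylene lactone F5, saponification (LiOH, THF–water, careful acidification at 0 °C) gives the hydroxy acid F6, and Mitsunobu lactonisation (PPh3, DIAD) closes the ring with SN2 inversion at C6. The fallback comes back at 14, so both C6 series converge.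

3. Step 18. Under the silyl triflate the doubly allylic C13–O9 bond of the bis(enol ether) may ionise and the spiro ring aromatise to a furan, or the acetal may eliminate incompletely. Fallback: stepwise formation of the enol ether in basic medium. Starting from 25, aqueous acetic acid hydrolyses the acetal to the lactol F7, and mesylation–elimination (MsCl, Et3N) dehydrates it to the dihydrofuran keto lactone F8. Kinetic enolisation and silylation (LiHMDS, TMSCl, −78 °C) then give the enol silane, so the fallback comes back at 26.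

**Further compounds**

F1 | step 17 | C10 tertiary alcohol of 24 (Markovnikov hydrate, C10 epimers) | CC1(O)CCC[C@]2(C)C(=O)O[C@H](C[C@@H](C)C3=CC(=O)[C@]4(CC(OC)OC4)O3)[C@H]12
F2 | step 17 | C10 methyl oxalate of F1 | COC(=O)C(=O)OC1(C)CCC[C@]2(C)C(=O)O[C@H](C[C@@H](C)C3=CC(=O)[C@]4(CC(OC)OC4)O3)[C@H]12
F3 | step 17 | C10 caesium oxalate | [Cs+].[O-]C(=O)C(=O)OC1(C)CCC[C@]2(C)C(=O)O[C@H](C[C@@H](C)C3=CC(=O)[C@]4(CC(OC)OC4)O3)[C@H]12
F4 | step 7 | 6-epi keto lactone (C6 epimer of 13) | O=C1CCC[C@]2(C)C(=O)O[C@@H](C[C@@H](C)C#C)[C@H]12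
F5 | step 7 | 6-epi methylene lactone (C6 epimer of 14) | C=C1CCC[C@]2(C)C(=O)O[C@@H](C[C@@H](C)C#C)[C@H]12
F6 | step 7 | 6-epi hydroxy acid from F5 | OC(=O)[C@@]1(C)CCCC(=C)[C@H]1[C@@H](O)C[C@@H](C)C#C
F7 | step 18 | C15 lactol of 25 (C15 epimers) | C[C@@H]1C[C@@H](O3)[C@H]2[C@@](C)(C3=O)CCC[C@]2(C)[C@@]12CC(=O)[C@]1(CC(O)OC1)O2
F8 | step 18 | 12-oxo-9α,13:15,16-diepoxylabd-14-en-19,6β-olide | C[C@@H]1C[C@@H](O3)[C@H]2[C@@](C)(C3=O)CCC[C@]2(C)[C@@]12CC(=O)[C@]1(C=COC1)O2
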